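**Retrosynthetic overview**

1. Feature: flavone ring A (C4a, C5, C6, C7, C8, C8a) is a phloroglucinol with oxygens at C5, C7 and C8a, and its C8 is bonded to C5' of flavanone ring B. C8 is therefore treated as the benzylic carbon of an aryl–CH2 triketide, and the hindered C8–C5' bond is the aryl–CH2 bond left by an aromatic Claisen rearrangement, not a cross-coupling.
2. Target ⇒ octabenzyl ether (hydrogenolysis) ⇒ flavanone ring C by enantioselective oxa-Michael closure of an arylidene β-keto ester, made from the flavone aldehyde and a phloroacetophenone-derived tert-butyl β-keto ester.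
3. Flavone ring C ⇒ 6-endo closure of an o-hydroxyaryl ynone ⇒ salicylaldehyde plus lithium arylacetylide; the salicylaldehyde comes from formylation and regioselective dibenzylation of the 2-arylphloroglucinol.
4. 2-Arylphloroglucinol ⇒ intramolecular Claisen condensation of methyl 6-aryl-3,5-dioxohexanoate ⇒ acetoacetate dianion plus arylacetaldehyde ⇒ 3-allyl-4,5-dihydroxybenzaldehyde ⇒ Claisen rearrangement of 4-O-allyl-3,4-dihydroxybenzaldehyde.
5. Ring order: flavone ring A (step 8), flavone ring C (step 14), flavanone ring C with C2 (step 19); flavanone ring A and both catechol rings are bought.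

Key step: step 8

Remark: the C8–C5' axis carries three ortho oxygen substituents and one hydrogen and is assumed to rotate at room temperature, so C2 of the flavanone is the only stereogenic element, as in the given SMILES.
Remark: the quinidine-derived thiourea is assumed to give the 2S series; the sense is to be checked on a small model arylidene, and the quinine-derived pseudoenantiomer is used if it proves opposite.

**Route**

Step 1
Reactants: 1 3,4-dihydroxybenzaldehyde; 2 allyl bromide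
Product: 3 4-(allyloxy)-3-hydroxybenzaldehyde
Conditions: NaHCO3, NaI (cat.), DMF, 40 °C
Reagents that add atoms: none
Why: Williamson etherification; the 4-hydroxyl, para to the formyl group, is the more acidic phenol and the one ionised by NaHCO3, so allylation should stop at the 4-O-monoether.

Step 2
Reactants: 3 4-(allyloxy)-3-hydroxybenzaldehyde
Product: 5 3-allyl-4,5-dihydroxybenzaldehyde, via Claisen dienone 4 (not isolated)
Conditions: N,N-diethylaniline, 190 °C, Ar
Reagents that add atoms: none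
Why: Aromatic Claisen rearrangement; the [3,3] shift can only be completed at C5, the one ortho position of the ether that bears hydrogen, and the dienone tautomerises to the catechol, which lays down the future C8–C5' bond as an aryl–CH2 bond.

Step 3
Reactants: 5 3-allyl-4,5-dihydroxybenzaldehyde
Product: 6 3-allyl-4,5-bis(benzyloxy)benzaldehyde
Conditions: BnBr, K2CO3, DMF, 60 °C
Reagents that add atoms: benzyl bromide, BrCc1ccccc1
Why: Double Williamson benzylation of the catechol under standard carbonate conditions, to which the aldehyde and the allyl group are inert.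

Step 4
Reactants: 6 3-allyl-4,5-bis(benzyloxy)benzaldehyde
Product: 7 2-[3-allyl-4,5-bis(benzyloxy)phenyl]-1,3-dioxolane
Conditions: HOCH2CH2OH, PPTS (cat.), toluene, reflux, Dean–Stark
Reagents that add atoms: ethylene glycol, OCCO
Why: Acid-catalysed acetalisation with azeotropic removal of water masks the aldehyde for the carbanion and base chemistry of steps 6 to 14, and PPTS is too weak an acid to move the allyl double bond.

Step 5
Reactants: 7 2-[3-allyl-4,5-bis(benzyloxy)phenyl]-1,3-dioxolane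
Product: 8 [2,3-bis(benzyloxy)-5-(1,3-dioxolan-2-yl)phenyl]acetaldehyde
Conditions: OsO4 (2 mol%), NaIO4, 2,6-lutidine, dioxane/H2O, rt
Reagents that add atoms: NaIO4 (oxygen passed on through OsO4), [Na+].[O-]I(=O)(=O)=O
Why: Lemieux–Johnson oxidation; OsO4 dihydroxylates the terminal alkene and NaIO4 cleaves the diol, while 2,6-lutidine keeps the medium neutral so that the dioxolane and the enolisable arylacetaldehyde (used crude) should survive.

Step 6
Reactants: 8 [2,3-bis(benzyloxy)-5-(1,3-dioxolan-2-yl)phenyl]acetaldehyde; 9 methyl acetoacetate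
Product: 11 methyl 6-[2,3-bis(benzyloxy)-5-(1,3-dioxolan-2-yl)phenyl]-5-hydroxy-3-oxohexanoate (racemic), via methyl acetoacetate dianion 10 (not isolated)
Conditions: NaH, THF, 0 °C; n-BuLi, 0 °C; then 8, −78 °C; aq NH4Cl
Reagents that add atoms: none
Why: Aldol addition of the acetoacetate dianion through its terminal carbon, which at −78 °C should add to the aldehyde faster than it enolises it; the carbinol centre is formed racemic and is removed in step 7.

Step 7
Reactants: 11 methyl 6-[2,3-bis(benzyloxy)-5-(1,3-dioxolan-2-yl)phenyl]-5-hydroxy-3-oxohexanoate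
Product: 12 methyl 6-[2,3-bis(benzyloxy)-5-(1,3-dioxolan-2-yl)phenyl]-3,5-dioxohexanoate
Conditions: DMP, pyridine, CH2Cl2, 0 °C to rt
Reagents that add atoms: none
Why: Dess–Martin oxidation of the secondary alcohol under pyridine buffering should give the 3,5-dioxo ester (largely enolised) without touching the acetal or the benzyl ethers; it is taken on without long storage.

Step 8
Reactants: 12 methyl 6-[2,3-bis(benzyloxy)-5-(1,3-dioxolan-2-yl)phenyl]-3,5-dioxohexanoate
Product: 14 2-[2,3-bis(benzyloxy)-5-(1,3-dioxolan-2-yl)phenyl]benzene-1,3,5-triol, via 2-arylcyclohexane-1,3,5-trione 13 (not isolated)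
Conditions: NaOCH3 (5 equiv), CH3OH, reflux, Ar; AcOH to pH 6 at 0 °C
Reagents that add atoms: none
Why: Methoxide deprotonates the 1,3-diketone and, in small equilibrium concentration, the C6 methylene, which is both benzylic and alpha to the C5 ketone; this carbanion adds to the C1 ester carbonyl and expels methoxide (intramolecular Claisen, Dieckmann-type condensation), forming the bond from flavone C8 to an oxygenated neighbour (C7 or C8a, equivalent by symmetry until step 10) and giving trione 13, which enolises to phloroglucinol 14. The closest known reaction is the base-induced Claisen cyclisation of methyl 3,5-dioxohexanoate to phloroglucinol, and here the aryl group makes C6–H more acidic than in the parent, so methoxide should suffice. The one ring formed, flavone ring A (C4a, C5, C6, C7, C8, C8a), closes in a 6-(enolendo)-exo-trig mode, which is allowed. No stereocentre is created. The selectivity needed is C-acylation by C6 over O-acylation by the C5 enol oxygen (which would give a 4-hydroxy-2-pyranone); lactone formation should be reversible in NaOCH3/CH3OH because methoxide reopens it to the ester, whereas the trione leaves the equilibrium as the aromatic phenoxide. The acetal and the benzyl ethers are inert to methoxide.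

Step 9
Reactants: 14 2-[2,3-bis(benzyloxy)-5-(1,3-dioxolan-2-yl)phenyl]benzene-1,3,5-triol
Product: 15 3-[2,3-bis(benzyloxy)-5-(1,3-dioxolan-2-yl)phenyl]-2,4,6-trihydroxybenzaldehyde
Conditions: MgCl2, Et3N, (CH2O)n (2.3 equiv), MeCN, 70 °C, Ar; pH 5 citrate work-up
Reagents that add atoms: paraformaldehyde (as formaldehyde), C=O
Why: Magnesium-mediated ortho-formylation (Casnati–Skattebøl type): formaldehyde is delivered inside the aryloxymagnesium complex to a ring carbon ortho to oxygen and the resulting alkoxide is oxidised by a second formaldehyde; the two free ring positions of 14 are equivalent by symmetry, the first formyl group deactivates the ring, and the basic medium spares the dioxolane.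

Step 10
Reactants: 15 3-[2,3-bis(benzyloxy)-5-(1,3-dioxolan-2-yl)phenyl]-2,4,6-trihydroxybenzaldehyde
Product: 16 4,6-bis(benzyloxy)-3-[2,3-bis(benzyloxy)-5-(1,3-dioxolan-2-yl)phenyl]-2-hydroxybenzaldehyde
Conditions: BnBr (2.1 equiv), K2CO3, DMF, rt
Reagents that add atoms: benzyl bromide, BrCc1ccccc1
Why: Williamson benzylation under steric and hydrogen-bond control: the hydroxyl para to the formyl group is the most acidic and the ortho hydroxyl next to ring hydrogen is open, while the ortho hydroxyl between the formyl group and the aryl ring is chelated and shielded and should stay free, which fixes this oxygen as O1 of the flavone and therefore the aryl group at C8.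

Step 11
Reactants: 17 3,4-bis(benzyloxy)benzaldehyde
Product: 18 1,2-bis(benzyloxy)-4-ethynylbenzene
Conditions: dimethyl (1-diazo-2-oxopropyl)phosphonate, K2CO3, MeOH, rt
Reagents that add atoms: dimethyl (1-diazo-2-oxopropyl)phosphonate, CC(=O)C(=[N+]=[N-])P(=O)(OC)OC
Why: Ohira–Bestmann (Seyferth–Gilbert) homologation of an aromatic aldehyde to the terminal alkyne under mild carbonate conditions.

Step 12
Reactants: 16 4,6-bis(benzyloxy)-3-[2,3-bis(benzyloxy)-5-(1,3-dioxolan-2-yl)phenyl]-2-hydroxybenzaldehyde; 18 1,2-bis(benzyloxy)-4-ethynylbenzene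
Product: 20 1-{4,6-bis(benzyloxy)-3-[2,3-bis(benzyloxy)-5-(1,3-dioxolan-2-yl)phenyl]-2-hydroxyphenyl}-3-[3,4-bis(benzyloxy)phenyl]prop-2-yn-1-ol (racemic), via lithium arylacetylide 19 (not isolated)
Conditions: 18 (3 equiv), n-BuLi, THF, −78 °C; then 16, −78 to 0 °C; aq NH4Cl
Reagents that add atoms: none
Why: 1,2-Addition of a lithium acetylide to the aldehyde; the first equivalent only deprotonates the phenol and the excess adds to the phenoxide aldehyde, giving a racemic propargylic alcohol whose centre is erased in step 13.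

Step 13
Reactants: 20 1-{4,6-bis(benzyloxy)-3-[2,3-bis(benzyloxy)-5-(1,3-dioxolan-2-yl)phenyl]-2-hydroxyphenyl}-3-[3,4-bis(benzyloxy)phenyl]prop-2-yn-1-ol
Product: 21 1-{4,6-bis(benzyloxy)-3-[2,3-bis(benzyloxy)-5-(1,3-dioxolan-2-yl)phenyl]-2-hydroxyphenyl}-3-[3,4-bis(benzyloxy)phenyl]prop-2-yn-1-one
Conditions: MnO2 (activated, excess), CH2Cl2, rt
Reagents that add atoms: none
Why: MnO2 oxidises the benzylic propargylic alcohol selectively to the ynone and should leave the phenol, the acetal and the benzyl ethers alone.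

Step 14
Reactants: 21 1-{4,6-bis(benzyloxy)-3-[2,3-bis(benzyloxy)-5-(1,3-dioxolan-2-yl)phenyl]-2-hydroxyphenyl}-3-[3,4-bis(benzyloxy)phenyl]prop-2-yn-1-one
Product: 23 5,7-bis(benzyloxy)-8-[2,3-bis(benzyloxy)-5-(1,3-dioxolan-2-yl)phenyl]-2-[3,4-bis(benzyloxy)phenyl]-4H-chromen-4-one, via beta-diethylamino enone 22 (not isolated)
Conditions: Et2NH (5 equiv), EtOH/THF, 50 °C
Reagents that add atoms: none
Why: Conjugate addition of diethylamine to the ynone gives the beta-amino enone, and the phenol then displaces the amine by addition–elimination, which enforces the 6-endo mode and closes flavone ring C (O1–C2) instead of the 5-exo aurone.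

Step 15
Reactants: 23 5,7-bis(benzyloxy)-8-[2,3-bis(benzyloxy)-5-(1,3-dioxolan-2-yl)phenyl]-2-[3,4-bis(benzyloxy)phenyl]-4H-chromen-4-one
Product: 24 3,4-bis(benzyloxy)-5-{5,7-bis(benzyloxy)-2-[3,4-bis(benzyloxy)phenyl]-4-oxo-4H-chromen-8-yl}benzaldehyde
Conditions: 1 M HCl, THF, rt
Reagents that add atoms: water, O
Why: Acid hydrolysis of the dioxolane; benzyl ethers and the flavone are stable to dilute HCl at room temperature.

Step 16
Reactants: 25 2,4,6-trihydroxyacetophenone
Product: 26 1-[2,4-bis(benzyloxy)-6-hydroxyphenyl]ethanone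
Conditions: BnBr (2.1 equiv), K2CO3, DMF, rt
Reagents that add atoms: benzyl bromide, BrCc1ccccc1
Why: Williamson benzylation; the hydroxyl hydrogen-bonded to the acetyl group is the least reactive, so two equivalents of benzyl bromide should leave exactly that one free.

Step 17
Reactants: 26 1-[2,4-bis(benzyloxy)-6-hydroxyphenyl]ethanone
Product: 27 tert-butyl 3-[2,4-bis(benzyloxy)-6-hydroxyphenyl]-3-oxopropanoate
Conditions: LiN(SiMe3)2 (3.3 equiv), THF, −78 °C; Boc2O, −78 to 0 °C; aq NH4Cl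
Reagents that add atoms: di-tert-butyl dicarbonate, CC(C)(C)OC(=O)OC(=O)OC(C)(C)C
Why: Claisen-type C-acylation of the phenoxide–enolate dianion at the methyl carbon by Boc2O, driven by deprotonation of the beta-keto ester with the third equivalent of base.

Step 18
Reactants: 24 3,4-bis(benzyloxy)-5-{5,7-bis(benzyloxy)-2-[3,4-bis(benzyloxy)phenyl]-4-oxo-4H-chromen-8-yl}benzaldehyde; 27 tert-butyl 3-[2,4-bis(benzyloxy)-6-hydroxyphenyl]-3-oxopropanoate
Product: 28 tert-butyl 2-[2,4-bis(benzyloxy)-6-hydroxybenzoyl]-3-(3,4-bis(benzyloxy)-5-{5,7-bis(benzyloxy)-2-[3,4-bis(benzyloxy)phenyl]-4-oxo-4H-chromen-8-yl}phenyl)prop-2-enoate (alkene isomers)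
Conditions: piperidine (cat.), AcOH (cat.), 4 Å molecular sieves, toluene, rt
Reagents that add atoms: none
Why: Knoevenagel condensation of the aldehyde with the active methylene of the beta-keto ester under piperidinium acetate catalysis with removal of water; the product is kept cold and used at once to limit uncatalysed ring closure.

Step 19
Reactants: 28 tert-butyl 2-[2,4-bis(benzyloxy)-6-hydroxybenzoyl]-3-(3,4-bis(benzyloxy)-5-{5,7-bis(benzyloxy)-2-[3,4-bis(benzyloxy)phenyl]-4-oxo-4H-chromen-8-yl}phenyl)prop-2-enoate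
Product: 30 (2S)-5,7-bis(benzyloxy)-2-{3,4-bis(benzyloxy)-5-[5,7-bis(benzyloxy)-2-(3,4-bis(benzyloxy)phenyl)-4-oxo-4H-chromen-8-yl]phenyl}chroman-4-one, via flavanone 3-carboxylate 29 (not isolated)
Conditions: N-[3,5-bis(trifluoromethyl)phenyl]-N'-(9-deoxy-epi-quinidin-9-yl)thiourea (10 mol%), toluene, −25 °C; then TsOH·H2O, 80 °C
Reagents that add atoms: none
Why: Enantioselective intramolecular oxa-Michael addition (6-endo-trig) in which the thiourea binds the beta-keto ester and the quinuclidine guides the phenol to one face of the arylidene, setting C2 as S under catalyst control, after which TsOH cleaves the tert-butyl ester and the beta-keto acid decarboxylates without passing through a ring-opened chalcone.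

Step 20
Reactants: 30 (2S)-5,7-bis(benzyloxy)-2-{3,4-bis(benzyloxy)-5-[5,7-bis(benzyloxy)-2-(3,4-bis(benzyloxy)phenyl)-4-oxo-4H-chromen-8-yl]phenyl}chroman-4-one
Product: 31 (2S)-2-{3-[2-(3,4-dihydroxyphenyl)-5,7-dihydroxy-4-oxo-4H-chromen-8-yl]-4,5-dihydroxyphenyl}-5,7-dihydroxychroman-4-one (CNP0224656.1)
Conditions: H2 (1 atm), Pd/C, THF/MeOH, rt
Reagents that add atoms: none
Why: Hydrogenolysis of the eight benzyl ethers over Pd/C under neutral conditions, in which the flavone double bond and the flavanone C2–O bond are normally kept and C2 cannot epimerise by base-induced ring opening; the reaction is stopped at full debenzylation.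

**Compound list**

1 | 3,4-dihydroxybenzaldehyde | O=Cc1ccc(O)c(O)c1 | starting material
2 | allyl bromide | C=CCBr | starting material
3 | 4-(allyloxy)-3-hydroxybenzaldehyde | O=Cc1ccc(OCC=C)c(O)c1 | intermediate
4 | 6-allyl-4-formyl-2-hydroxycyclohexa-2,4-dien-1-one (Claisen dienone) | O=CC1=CC(CC=C)C(=O)C(O)=C1 | intermediate (not isolated)
5 | 3-allyl-4,5-dihydroxybenzaldehyde | O=Cc1cc(O)c(O)c(CC=C)c1 | intermediate
6 | 3-allyl-4,5-bis(benzyloxy)benzaldehyde | O=Cc1cc(CC=C)c(OCc2ccccc2)c(OCc2ccccc2)c1 | intermediate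
7 | 2-[3-allyl-4,5-bis(benzyloxy)phenyl]-1,3-dioxolane | C=CCc1cc(C2OCCO2)cc(OCc2ccccc2)c1OCc1ccccc1 | intermediate
8 | [2,3-bis(benzyloxy)-5-(1,3-dioxolan-2-yl)phenyl]acetaldehyde | O=CCc1cc(C2OCCO2)cc(OCc2ccccc2)c1OCc1ccccc1 | intermediate
9 | methyl acetoacetate | COC(=O)CC(C)=O | starting material
10 | sodium lithium dianion of methyl acetoacetate | COC(=O)[CH-]C(=O)[CH2-].[Na+].[Li+] | intermediate (not isolated)
11 | methyl 6-[2,3-bis(benzyloxy)-5-(1,3-dioxolan-2-yl)phenyl]-5-hydroxy-3-oxohexanoate (racemic) | COC(=O)CC(=O)CC(O)Cc1cc(C2OCCO2)cc(OCc2ccccc2)c1OCc1ccccc1 | intermediate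
12 | methyl 6-[2,3-bis(benzyloxy)-5-(1,3-dioxolan-2-yl)phenyl]-3,5-dioxohexanoate | COC(=O)CC(=O)CC(=O)Cc1cc(C2OCCO2)cc(OCc2ccccc2)c1OCc1ccccc1 | intermediate (key-step precursor)
13 | 2-[2,3-bis(benzyloxy)-5-(1,3-dioxolan-2-yl)phenyl]cyclohexane-1,3,5-trione | O=C1CC(=O)C(C(=O)C1)c1cc(C2OCCO2)cc(OCc2ccccc2)c1OCc1ccccc1 | intermediate (not isolated)
14 | 2-[2,3-bis(benzyloxy)-5-(1,3-dioxolan-2-yl)phenyl]benzene-1,3,5-triol | Oc1cc(O)c(-c2cc(C3OCCO3)cc(OCc3ccccc3)c2OCc2ccccc2)c(O)c1 | intermediate (key-step product)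
15 | 3-[2,3-bis(benzyloxy)-5-(1,3-dioxolan-2-yl)phenyl]-2,4,6-trihydroxybenzaldehyde | O=Cc1c(O)cc(O)c(-c2cc(C3OCCO3)cc(OCc3ccccc3)c2OCc2ccccc2)c1O | intermediate
16 | 4,6-bis(benzyloxy)-3-[2,3-bis(benzyloxy)-5-(1,3-dioxolan-2-yl)phenyl]-2-hydroxybenzaldehyde | O=Cc1c(OCc2ccccc2)cc(OCc2ccccc2)c(-c2cc(C3OCCO3)cc(OCc3ccccc3)c2OCc2ccccc2)c1O | intermediate
17 | 3,4-bis(benzyloxy)benzaldehyde | O=Cc1ccc(OCc2ccccc2)c(OCc2ccccc2)c1 | starting material
18 | 1,2-bis(benzyloxy)-4-ethynylbenzene | C#Cc1ccc(OCc2ccccc2)c(OCc2ccccc2)c1 | intermediate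
19 | lithium [3,4-bis(benzyloxy)phenyl]acetylide | [Li]C#Cc1ccc(OCc2ccccc2)c(OCc2ccccc2)c1 | intermediate (not isolated)
20 | 1-{4,6-bis(benzyloxy)-3-[2,3-bis(benzyloxy)-5-(1,3-dioxolan-2-yl)phenyl]-2-hydroxyphenyl}-3-[3,4-bis(benzyloxy)phenyl]prop-2-yn-1-ol (racemic) | OC(C#Cc1ccc(OCc2ccccc2)c(OCc2ccccc2)c1)c1c(OCc2ccccc2)cc(OCc2ccccc2)c(-c2cc(C3OCCO3)cc(OCc3ccccc3)c2OCc2ccccc2)c1O | intermediate
21 | 1-{4,6-bis(benzyloxy)-3-[2,3-bis(benzyloxy)-5-(1,3-dioxolan-2-yl)phenyl]-2-hydroxyphenyl}-3-[3,4-bis(benzyloxy)phenyl]prop-2-yn-1-one | O=C(C#Cc1ccc(OCc2ccccc2)c(OCc2ccccc2)c1)c1c(OCc2ccccc2)cc(OCc2ccccc2)c(-c2cc(C3OCCO3)cc(OCc3ccccc3)c2OCc2ccccc2)c1O | intermediate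
22 | 1-{4,6-bis(benzyloxy)-3-[2,3-bis(benzyloxy)-5-(1,3-dioxolan-2-yl)phenyl]-2-hydroxyphenyl}-3-[3,4-bis(benzyloxy)phenyl]-3-(diethylamino)prop-2-en-1-one | CCN(CC)C(=CC(=O)c1c(OCc2ccccc2)cc(OCc2ccccc2)c(-c2cc(C3OCCO3)cc(OCc3ccccc3)c2OCc2ccccc2)c1O)c1ccc(OCc2ccccc2)c(OCc2ccccc2)c1 | intermediate (not isolated)
23 | 5,7-bis(benzyloxy)-8-[2,3-bis(benzyloxy)-5-(1,3-dioxolan-2-yl)phenyl]-2-[3,4-bis(benzyloxy)phenyl]-4H-chromen-4-one | O=c1cc(-c2ccc(OCc3ccccc3)c(OCc3ccccc3)c2)oc2c(-c3cc(C4OCCO4)cc(OCc4ccccc4)c3OCc3ccccc3)c(OCc3ccccc3)cc(OCc3ccccc3)c12 | intermediate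
24 | 3,4-bis(benzyloxy)-5-{5,7-bis(benzyloxy)-2-[3,4-bis(benzyloxy)phenyl]-4-oxo-4H-chromen-8-yl}benzaldehyde | O=Cc1cc(OCc2ccccc2)c(OCc2ccccc2)c(-c2c(OCc3ccccc3)cc(OCc3ccccc3)c3c(=O)cc(-c4ccc(OCc5ccccc5)c(OCc5ccccc5)c4)oc23)c1 | intermediate
25 | 2,4,6-trihydroxyacetophenone | CC(=O)c1c(O)cc(O)cc1O | starting material
26 | 1-[2,4-bis(benzyloxy)-6-hydroxyphenyl]ethanone | CC(=O)c1c(O)cc(OCc2ccccc2)cc1OCc1ccccc1 | intermediate
27 | tert-butyl 3-[2,4-bis(benzyloxy)-6-hydroxyphenyl]-3-oxopropanoate | CC(C)(C)OC(=O)CC(=O)c1c(O)cc(OCc2ccccc2)cc1OCc1ccccc1 | intermediate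
28 | tert-butyl 2-[2,4-bis(benzyloxy)-6-hydroxybenzoyl]-3-(3,4-bis(benzyloxy)-5-{5,7-bis(benzyloxy)-2-[3,4-bis(benzyloxy)phenyl]-4-oxo-4H-chromen-8-yl}phenyl)prop-2-enoate (alkene isomers) | CC(C)(C)OC(=O)C(=Cc1cc(OCc2ccccc2)c(OCc2ccccc2)c(-c2c(OCc3ccccc3)cc(OCc3ccccc3)c3c(=O)cc(-c4ccc(OCc5ccccc5)c(OCc5ccccc5)c4)oc23)c1)C(=O)c1c(O)cc(OCc2ccccc2)cc1OCc1ccccc1 | intermediate
29 | tert-butyl (2S)-5,7-bis(benzyloxy)-2-{3,4-bis(benzyloxy)-5-[5,7-bis(benzyloxy)-2-(3,4-bis(benzyloxy)phenyl)-4-oxo-4H-chromen-8-yl]phenyl}-4-oxochromane-3-carboxylate (C3 not defined) | O=C1C(C(=O)OC(C)(C)C)[C@@H](c2cc(OCc3ccccc3)c(OCc3ccccc3)c(-c3c(OCc4ccccc4)cc(OCc4ccccc4)c4c(=O)cc(-c5ccc(OCc6ccccc6)c(OCc6ccccc6)c5)oc34)c2)Oc2cc(OCc3ccccc3)cc(OCc3ccccc3)c21 | intermediate (not isolated)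
30 | (2S)-5,7-bis(benzyloxy)-2-{3,4-bis(benzyloxy)-5-[5,7-bis(benzyloxy)-2-(3,4-bis(benzyloxy)phenyl)-4-oxo-4H-chromen-8-yl]phenyl}chroman-4-one | O=C1C[C@@H](c2cc(OCc3ccccc3)c(OCc3ccccc3)c(-c3c(OCc4ccccc4)cc(OCc4ccccc4)c4c(=O)cc(-c5ccc(OCc6ccccc6)c(OCc6ccccc6)c5)oc34)c2)Oc2cc(OCc3ccccc3)cc(OCc3ccccc3)c21 | intermediate
31 | (2S)-2-{3-[2-(3,4-dihydroxyphenyl)-5,7-dihydroxy-4-oxo-4H-chromen-8-yl]-4,5-dihydroxyphenyl}-5,7-dihydroxychroman-4-one | O=C1C[C@@H](c2cc(O)c(O)c(-c3c(O)cc(O)c4c(=O)cc(-c5ccc(O)c(O)c5)oc34)c2)Oc2cc(O)cc(O)c21 | target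

**Step count and risks**

Total step count: 20. Longest linear sequence: 17 steps (steps 1–10, 12–15, 18–20). The only stereocentre, C2 of the flavanone, is set in step 19 and meets only neutral hydrogenolysis afterwards.

Steps most likely to fail:

1. Step 8. The chain may close through oxygen to a 4-hydroxy-2-pyranone that methoxide does not return to the open ester, or the diketone may be cut by retro-Claisen attack of methoxide before the benzylic carbanion reaches the ester. The fallback drops ring construction and makes the biaryl bond by cross-coupling; it sets out from 1 and from purchased luteolin and comes back at 24.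
   - Bromination of 1 (Br2, AcOH) should give 3-bromo-4,5-dihydroxybenzaldehyde F1.
   - Benzylation (BnBr, K2CO3, DMF) gives 3,4-bis(benzyloxy)-5-bromobenzaldehyde F2.
   - Miyaura borylation (B2pin2, PdCl2(dppf), KOAc, dioxane, 90 °C) gives 3,4-bis(benzyloxy)-5-(4,4,5,5-tetramethyl-1,3,2-dioxaborolan-2-yl)benzaldehyde F3.
   - Luteolin is perbenzylated (BnBr, K2CO3, DMF, 80 °C) to 5,7-bis(benzyloxy)-2-[3,4-bis(benzyloxy)phenyl]-4H-chromen-4-one F4.
   - Iodination at C8, the ring carbon between two oxygenated carbons (N-iodosuccinimide, CF3CO2H cat., CH2Cl2), gives 5,7-bis(benzyloxy)-2-[3,4-bis(benzyloxy)phenyl]-8-iodo-4H-chromen-4-one F5.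
   - Suzuki–Miyaura coupling of F3 with F5 (Pd(OAc)2, SPhos, K3PO4, toluene/H2O, 90 °C) should give 24.

2. Step 10. The two hydroxyls ortho to the formyl group may not be told apart well enough, so that the second benzyl group enters in part at the hindered oxygen and the wrong hydroxyl is left for flavone closure (leading to the 6-aryl isomer). The fallback inverts the order so that the regiochemistry is fixed by constitution; it sets out from 14 and comes back at 16.
   - Mitsunobu mono-benzylation (BnOH, PPh3, diisopropyl azodicarboxylate, THF, 0 °C), which is O-selective and favours the unhindered hydroxyl para to the aryl group, gives 5-(benzyloxy)-2-[2,3-bis(benzyloxy)-5-(1,3-dioxolan-2-yl)phenyl]benzene-1,3-diol F6.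
   - Magnesium-mediated formylation (MgCl2, Et3N, (CH2O)n, MeCN) can then only place the formyl group between the benzyloxy carbon and a hindered hydroxyl, giving 6-(benzyloxy)-3-[2,3-bis(benzyloxy)-5-(1,3-dioxolan-2-yl)phenyl]-2,4-dihydroxybenzaldehyde F7.
   - Benzylation of the one non-chelated hydroxyl (BnBr 1.05 equiv, K2CO3, DMF) gives 16.

3. Step 19. Uncatalysed or piperidine-carried ring closure of 28, or a poor fit of the catalyst with the large biaryl arylidene, may give poor facial selectivity, and part of the material may racemise by ring opening during the acid decarboxylation. The fallback makes the racemate and resolves it; it sets out from 24 and 26 and comes back at 30.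
   - Claisen–Schmidt condensation (KOH, EtOH/THF, rt) gives the (E)-chalcone 1-[2,4-bis(benzyloxy)-6-hydroxyphenyl]-3-(3,4-bis(benzyloxy)-5-{5,7-bis(benzyloxy)-2-[3,4-bis(benzyloxy)phenyl]-4-oxo-4H-chromen-8-yl}phenyl)prop-2-en-1-one F8.
   - NaOAc in refluxing EtOH closes it to the racemic flavanone F9.
   - Preparative HPLC on an amylose tris(3,5-dimethylphenylcarbamate) phase separates the enantiomers and delivers 30.

Further compounds
F1 | step 8 | 3-bromo-4,5-dihydroxybenzaldehyde | O=Cc1cc(O)c(O)c(Br)c1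
F2 | step 8 | 3,4-bis(benzyloxy)-5-bromobenzaldehyde | O=Cc1cc(OCc2ccccc2)c(OCc2ccccc2)c(Br)c1
F3 | step 8 | 3,4-bis(benzyloxy)-5-(4,4,5,5-tetramethyl-1,3,2-dioxaborolan-2-yl)benzaldehyde | O=Cc1cc(OCc2ccccc2)c(OCc2ccccc2)c(B2OC(C)(C)C(C)(C)O2)c1
F4 | step 8 | 5,7-bis(benzyloxy)-2-[3,4-bis(benzyloxy)phenyl]-4H-chromen-4-one | O=c1cc(-c2ccc(OCc3ccccc3)c(OCc3ccccc3)c2)oc2cc(OCc3ccccc3)cc(OCc3ccccc3)c12
F5 | step 8 | 5,7-bis(benzyloxy)-2-[3,4-bis(benzyloxy)phenyl]-8-iodo-4H-chromen-4-one | O=c1cc(-c2ccc(OCc3ccccc3)c(OCc3ccccc3)c2)oc2c(I)c(OCc3ccccc3)cc(OCc3ccccc3)c12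
F6 | step 10 | 5-(benzyloxy)-2-[2,3-bis(benzyloxy)-5-(1,3-dioxolan-2-yl)phenyl]benzene-1,3-diol | Oc1cc(OCc2ccccc2)cc(O)c1-c1cc(C2OCCO2)cc(OCc2ccccc2)c1OCc1ccccc1
F7 | step 10 | 6-(benzyloxy)-3-[2,3-bis(benzyloxy)-5-(1,3-dioxolan-2-yl)phenyl]-2,4-dihydroxybenzaldehyde | O=Cc1c(OCc2ccccc2)cc(O)c(-c2cc(C3OCCO3)cc(OCc3ccccc3)c2OCc2ccccc2)c1O
F8 | step 19 | (E)-1-[2,4-bis(benzyloxy)-6-hydroxyphenyl]-3-(3,4-bis(benzyloxy)-5-{5,7-bis(benzyloxy)-2-[3,4-bis(benzyloxy)phenyl]-4-oxo-4H-chromen-8-yl}phenyl)prop-2-en-1-one | O=C(/C=C/c1cc(OCc2ccccc2)c(OCc2ccccc2)c(-c2c(OCc3ccccc3)cc(OCc3ccccc3)c3c(=O)cc(-c4ccc(OCc5ccccc5)c(OCc5ccccc5)c4)oc23)c1)c1c(O)cc(OCc2ccccc2)cc1OCc1ccccc1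
F9 | step 19 | racemic 5,7-bis(benzyloxy)-2-{3,4-bis(benzyloxy)-5-[5,7-bis(benzyloxy)-2-(3,4-bis(benzyloxy)phenyl)-4-oxo-4H-chromen-8-yl]phenyl}chroman-4-one | O=C1CC(c2cc(OCc3ccccc3)c(OCc3ccccc3)c(-c3c(OCc4ccccc4)cc(OCc4ccccc4)c4c(=O)cc(-c5ccc(OCc6ccccc6)c(OCc6ccccc6)c5)oc34)c2)Oc2cc(OCc3ccccc3)cc(OCc3ccccc3)c21
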